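**Plan**
1. Retrosynthesis: C17 is cut from C8 (vinyl carbanion plus ketone, then ozonolysis); the Z-enoate is cut at C13–C16 and C14–C15 (syn-carbocupration of an ynoate made by carboxylating a terminal alkyne); ring A is cut at C2–C3; then C9–C11, C10–C1 and C4–C5 are cut back to 2-methylcyclohex-2-enone.
2. Forward: ring B is the commercial cyclohexenone ring; C4–C5 comes from an Ireland–Claisen rearrangement, the enone from allylic oxidation, C10–C1 and C9–C11 from conjugate addition and enolate alkylation; ring A is closed last, by the C2–C3 bond.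
3. Enabling feature: C3 is an acyl carbon on the quaternary, non-enolizable C4 (gem-dimethyl), and C2 is the primary end of the two-carbon arm on quaternary C10; the two arms sit trans-diequatorial on ring B, so a C2 carbanion can only attack C3 and can only give the trans-fused ring A.
4. Stereochemistry: a CBS reduction sets one carbinol center and the Claisen step relays it to C5; C10 follows by anti conjugate addition, C9 by equilibration, C3 by axial hydride delivery, C8 by equatorial Grignard attack (axial C10 methyl blocks the other path), and the Z-alkene by syn-carbocupration.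

Key step: step 11

Remark: ring positions are cited in labdane numbering (C1–C10 decalin, C11–C16 side chain, C17 formyl carbon); the target is the (3R,5S,8R,9S,10R) isomer, i.e. the ent-labdane series, so the skeleton is built de novo rather than from normal-series chiral-pool labdanes.

**Step 1**
Reactants: 1 2-methylcyclohex-2-en-1-one
Product: 2 (R)-2-methylcyclohex-2-en-1-ol
Conditions: (S)-2-methyl-CBS-oxazaborolidine (10 mol%), BH3·SMe2, THF, −20 °C; MeOH quench
Reagents that add atoms: none
Why: Corey–Bakshi–Shibata reduction, in which the ketone should bind the oxazaborolidine anti to the bulkier 2-methylalkenyl arm so that hydride delivery gives the (R)-carbinol, the only center in the route set by a chiral reagent.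

**Step 2**
Reactants: 2 (R)-2-methylcyclohex-2-en-1-ol; 3 2-methylpropanoyl chloride
Product: 4 (R)-2-methylcyclohex-2-en-1-yl 2-methylpropanoate
Conditions: Et3N, DMAP (cat.), CH2Cl2, 0 °C
Reagents that add atoms: none
Why: DMAP-catalysed acylation of a secondary allylic alcohol, which leaves the stereocenter untouched.

**Step 3**
Reactants: 4 (R)-2-methylcyclohex-2-en-1-yl 2-methylpropanoate
Product: 8 methyl 2-methyl-2-[(1S)-2-methylcyclohex-2-en-1-yl]propanoate, via silyl ketene acetal 5 (not isolated), via trimethylsilyl ester 6 (not isolated), via carboxylic acid 7 (not isolated)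
Conditions: LDA, THF, −78 °C; TMSCl/Et3N; −78 to 60 °C; 1 M HCl; then TMSCHN2, PhMe/MeOH, 0 °C
Reagents that add atoms: trimethylsilyldiazomethane, C[Si](C)(C)C=[N+]=[N-]
Why: Ireland–Claisen rearrangement, in which the symmetric α,α-dimethyl ketene acetal (no E/Z issue) rearranges suprafacially and forms the quaternary C4–C5 bond on the face that carried the C–O bond, so the carbinol chirality is relayed to C5 (S) before hydrolysis and diazoalkane esterification.

**Step 4**
Reactants: 8 methyl 2-methyl-2-[(1S)-2-methylcyclohex-2-en-1-yl]propanoate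
Product: 9 methyl 2-methyl-2-[(1S)-2-methyl-4-oxocyclohex-2-en-1-yl]propanoate
Conditions: Rh2(C6H10NO)4 (dirhodium tetracaprolactamate, 1 mol%), t-BuOOH (70% aq.), K2CO3, CH2Cl2, rt
Reagents that add atoms: tert-butyl hydroperoxide, CC(C)(C)OO
Why: allylic C–H oxidation by tert-butylperoxyl radicals, which should take place at the unhindered ring CH2 next to the CH= carbon and not at the methine shielded by the quaternary carbon, giving the 3-methyl-4-substituted cyclohexenone.

**Step 5**
Reactants: 9 methyl 2-methyl-2-[(1S)-2-methyl-4-oxocyclohex-2-en-1-yl]propanoate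
Product: 10 methyl 2-[(1S,2R)-2-ethenyl-2-methyl-4-(trimethylsilyloxy)cyclohex-3-en-1-yl]-2-methylpropanoate
Conditions: CH2=CHMgBr, CuBr·SMe2 (20 mol%), TMSCl, HMPA, THF, −78 to −40 °C; Et3N, pentane work-up
Reagents that add atoms: vinylmagnesium bromide, C=C[Mg]Br; chlorotrimethylsilane, C[Si](C)(C)Cl
Why: copper-catalysed, TMSCl-accelerated conjugate addition, in which the bulky C5 substituent lies pseudoaxial (A1,2 strain with the C10 methyl) and the vinyl group adds anti to it, setting quaternary C10 and storing the regiodefined enolate as its silyl ether.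

**Step 6**
Reactants: 11 4-(trimethylsilyl)but-3-yn-1-ol
Product: 12 4-(trimethylsilyl)but-3-yn-1-yl trifluoromethanesulfonate
Conditions: Tf2O, pyridine, CH2Cl2, −78 to 0 °C; used at once
Reagents that add atoms: trifluoromethanesulfonic anhydride, O=S(=O)(OS(=O)(=O)C(F)(F)F)C(F)(F)F
Why: sulfonylation of a primary alcohol, chosen because the homopropargylic triflate alkylates hindered enolates at low temperature where the iodide would mainly eliminate.

**Step 7**
Reactants: 10 silyl enol ether; 12 4-(trimethylsilyl)but-3-yn-1-yl trifluoromethanesulfonate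
Product: 14 methyl 2-{(1S,2R,3R)-2-ethenyl-2-methyl-4-oxo-3-[4-(trimethylsilyl)but-3-yn-1-yl]cyclohexyl}-2-methylpropanoate (butynyl chain cis to vinyl; 9-epi series), via lithium enolate 13 (not isolated)
Conditions: MeLi (1.05 equiv), THF, 0 °C; then 12, −78 to −20 °C
Reagents that add atoms: none
Why: regiospecific enolate generation from the silyl enol ether followed by SN2 alkylation, in which the electrophile should enter anti to the axial C10 methyl to give mainly the 9-epimer drawn; either C9 epimer serves, because C9 is equilibrated at step 13.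

**Step 8**
Reactants: 14 keto ester
Product: 15 ethylene ketal of 14 (1,3-dioxolane at C8)
Conditions: HOCH2CH2OH, TsOH·H2O (cat.), benzene, reflux (Dean–Stark)
Reagents that add atoms: ethylene glycol, OCCO
Why: acid-catalysed ketalization masks the only ketone before the hydroboration and organolithium steps.

**Step 9**
Reactants: 15 ketal
Product: 17 primary alcohol (C10 arm is CH2CH2OH), via alkylborane 16 (not isolated)
Conditions: 9-BBN, THF, 0 °C to rt; then aq. NaOAc, 30% H2O2, 0 °C
Reagents that add atoms: hydrogen peroxide, OO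
Why: anti-Markovnikov hydroboration–oxidation, in which 9-BBN should add to the monosubstituted vinyl group much faster than to the silyl-capped internal alkyne, and buffered oxidation spares the alkynylsilane.

**Step 10**
Reactants: 17 primary alcohol
Product: 18 primary iodide (C10 arm is CH2CH2I)
Conditions: I2, PPh3, imidazole, CH2Cl2, 0 °C to rt
Reagents that add atoms: iodine, II
Why: Appel-type iodination of an unhindered primary alcohol under buffered conditions that leave the ketal intact.

**Step 11**
Reactants: 18 iodo ester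
Product: 21 trans-decalin ketone (4,4,10-trimethyl-3-oxo; C8 ethylene ketal; 4-(trimethylsilyl)but-3-ynyl at C9), via alkyllithium 19 (not isolated), via tetrahedral lithium alkoxide 20 (not isolated)
Conditions: t-BuLi (2.1 equiv), Et2O/pentane, −78 °C; warm to 0 °C; aq. NH4Cl
Reagents that add atoms: none
Why: Iodine–lithium exchange (through the iodine ate complex; the second equivalent of t-BuLi destroys t-BuI) is far faster at −78 °C than addition to the α-quaternary ester and gives primary alkyllithium 19, whose C2 attacks the C3 ester carbonyl to give alkoxide 20, which loses methoxide only on warming or work-up, so no second addition occurs. The closest known reaction type is the Parham-type anionic cyclization, halogen–lithium exchange followed by intramolecular nucleophilic acyl substitution on an ester. Ring A closes in the 6-exo-trig mode through a chair-like transition state in which the C10–C1 and C5–C4 bonds are both equatorial on ring B, so only the trans-decalin can form. No stereocenter is created (C3 becomes sp2 and is set in step 12); the ring fusion is fixed by C5 and C10 from steps 3 and 5. The step needs exchange to beat direct attack of t-BuLi on the ester and needs the ester to be the only electrophile in reach; this is secured by the shielding of the ester, by the absence of any acidic or enolizable C–H (C4 is quaternary, the alkyne is silyl-capped) and by the ketal at C8, which removes the five-ring carbonyl competitor.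

**Step 12**
Reactants: 21 trans-decalin ketone
Product: 22 (3R)-alcohol of 21 (equatorial 3-OH; ketal and alkynylsilane kept)
Conditions: NaBH4, MeOH/THF, 0 °C
Reagents that add atoms: none
Why: borohydride reduction, in which axial hydride attack on the face opposite the C10 methyl should give the equatorial 3-OH, the usual outcome for 4,4-dimethyl-3-oxo trans-decalins.

**Step 13**
Reactants: 22 hydroxy ketal
Product: 24 (3R,5S,9S,10R)-9-(but-3-yn-1-yl)-3-hydroxy-4,4,10-trimethyl-trans-decalin-8-one, via 9-epi hydroxy ketone 23 (not isolated)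
Conditions: 1 M HCl, THF, rt; then NaOMe, MeOH, 50 °C
Reagents that add atoms: water, O
Why: ketal hydrolysis, then base-mediated enolization toward C9, which should place the side chain equatorial and cis to the C10 methyl (the thermodynamic arrangement in the trans-decalin), while methoxide also removes the alkyne silyl group.

**Step 14**
Reactants: 24 hydroxy ketone
Product: 25 8-ethenyl-3,8-diol (8-OH axial, syn to the C10 methyl; but-3-ynyl at C9)
Conditions: CH2=CHMgBr (excess), LaCl3·2LiCl, THF, 0 °C
Reagents that add atoms: vinylmagnesium bromide, C=C[Mg]Br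
Why: Grignard 1,2-addition with a Lewis acid additive that suppresses enolization, in which the axial C10 methyl blocks the axial trajectory so the vinyl group should enter equatorially and leave the new 8-OH axial, as in the target.

**Step 15**
Reactants: 25 alkynyl diol
Product: 27 methyl ynoate (C≡C–CO2Me at C13–C15), via ynoic acid 26 (not isolated)
Conditions: n-BuLi (3.3 equiv), THF, −78 °C; CO2; 1 M HCl; then TMSCHN2, PhMe/MeOH, 0 °C
Reagents that add atoms: carbon dioxide, O=C=O; trimethylsilyldiazomethane, C[Si](C)(C)C=[N+]=[N-]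
Why: carboxylation of the lithium acetylide within the alkoxide–acetylide trianion, where the carbonates formed at oxygen revert on acidification, followed by methylation of the carboxylic acid only.

**Step 16**
Reactants: 27 methyl ynoate
Product: 28 methyl (Z)-3-methylpent-2-enoate side chain on the 8-ethenyl-3,8-diol
Conditions: Me2CuLi (from CuI and MeLi, excess), THF, −78 °C; MeOH then aq. NH4Cl at −78 °C
Reagents that add atoms: lithium dimethylcuprate, [Li+].C[Cu-]C
Why: syn-carbocupration of the ynoate places methyl and copper cis, so protonation with retention at −78 °C should give the Z-enoate (ring-bearing chain cis to the ester), and the addition should outpace oxa-Michael attack by the hindered tertiary alkoxide.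

**Step 17**
Reactants: 28 vinyl carbinol enoate
Product: 30 methyl (2Z)-5-[(1S,2R,4aS,6R,8aR)-2-formyl-2,6-dihydroxy-5,5,8a-trimethyldecahydronaphthalen-1-yl]-3-methylpent-2-enoate (target), via ozonide 29 (not isolated)
Conditions: O3, CH2Cl2, −78 °C (indicator dye end point); then Me2S, −78 °C to rt
Reagents that add atoms: ozone, [O-][O+]=O
Why: ozonolysis with reductive work-up (Criegee mechanism), in which the monosubstituted vinyl group should react much faster than the conjugated, electron-poor trisubstituted enoate when ozone is titrated, giving the α-hydroxy aldehyde.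

**Compound list**
1 | 2-methylcyclohex-2-en-1-one | CC1=CCCCC1=O | starting material
2 | (R)-2-methylcyclohex-2-en-1-ol | O[C@@H]1CCCC=C1C | intermediate
3 | 2-methylpropanoyl chloride | CC(C)C(Cl)=O | starting material
4 | (R)-2-methylcyclohex-2-en-1-yl 2-methylpropanoate | CC(C)C(=O)O[C@@H]1CCCC=C1C | intermediate
5 | silyl ketene acetal of 4 | CC(C)=C(O[Si](C)(C)C)O[C@@H]1CCCC=C1C | intermediate (not isolated)
6 | trimethylsilyl 2-methyl-2-[(1S)-2-methylcyclohex-2-en-1-yl]propanoate | C[Si](C)(C)OC(=O)C(C)(C)[C@H]1CCCC=C1C | intermediate (not isolated)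
7 | 2-methyl-2-[(1S)-2-methylcyclohex-2-en-1-yl]propanoic acid | OC(=O)C(C)(C)[C@H]1CCCC=C1C | intermediate (not isolated)
8 | methyl 2-methyl-2-[(1S)-2-methylcyclohex-2-en-1-yl]propanoate | COC(=O)C(C)(C)[C@H]1CCCC=C1C | intermediate
9 | methyl 2-methyl-2-[(1S)-2-methyl-4-oxocyclohex-2-en-1-yl]propanoate | COC(=O)C(C)(C)[C@H]1CCC(=O)C=C1C | intermediate
10 | methyl 2-[(1S,2R)-2-ethenyl-2-methyl-4-(trimethylsilyloxy)cyclohex-3-en-1-yl]-2-methylpropanoate | C[Si](C)(C)OC1=C[C@](C)(C=C)[C@@H](C(C)(C)C(=O)OC)CC1 | intermediate
11 | 4-(trimethylsilyl)but-3-yn-1-ol | C[Si](C)(C)C#CCCO | starting material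
12 | 4-(trimethylsilyl)but-3-yn-1-yl trifluoromethanesulfonate | C[Si](C)(C)C#CCCOS(=O)(=O)C(F)(F)F | intermediate
13 | lithium enolate of 10 (O–Li in place of O–SiMe3) | [Li]OC1=C[C@](C)(C=C)[C@@H](C(C)(C)C(=O)OC)CC1 | intermediate (not isolated)
14 | methyl 2-{(1S,2R,3R)-2-ethenyl-2-methyl-4-oxo-3-[4-(trimethylsilyl)but-3-yn-1-yl]cyclohexyl}-2-methylpropanoate | C[Si](C)(C)C#CCC[C@@H]1[C@](C)(C=C)[C@@H](C(C)(C)C(=O)OC)CCC1=O | intermediate
15 | ethylene ketal of 14 | C[Si](C)(C)C#CCC[C@@H]1[C@](C)(C=C)[C@@H](C(C)(C)C(=O)OC)CCC12OCCO2 | intermediate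
16 | B-alkyl-9-borabicyclo[3.3.1]nonane from 15 (boron on C2) | C[Si](C)(C)C#CCC[C@@H]1[C@](C)(CCB2C3CCCC2CCC3)[C@@H](C(C)(C)C(=O)OC)CCC14OCCO4 | intermediate (not isolated)
17 | primary alcohol (C10 arm CH2CH2OH) | C[Si](C)(C)C#CCC[C@@H]1[C@](C)(CCO)[C@@H](C(C)(C)C(=O)OC)CCC12OCCO2 | intermediate
18 | primary iodide (C10 arm CH2CH2I) | C[Si](C)(C)C#CCC[C@@H]1[C@](C)(CCI)[C@@H](C(C)(C)C(=O)OC)CCC12OCCO2 | intermediate
19 | primary alkyllithium (C10 arm CH2CH2Li) | C[Si](C)(C)C#CCC[C@@H]1[C@](C)(CC[Li])[C@@H](C(C)(C)C(=O)OC)CCC12OCCO2 | intermediate (not isolated)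
20 | ring-closed lithium hemiketal alkoxide (C3 bears OLi and OMe) | C[Si](C)(C)C#CCC[C@@H]1[C@]2(C)CCC(O[Li])(OC)C(C)(C)[C@H]2CCC13OCCO3 | intermediate (not isolated)
21 | trans-decalin ketone: 4,4,10-trimethyl-3-oxo, C8 ethylene ketal, 4-(trimethylsilyl)but-3-ynyl at C9 (9-epi) | C[Si](C)(C)C#CCC[C@@H]1[C@]2(C)CCC(=O)C(C)(C)[C@H]2CCC13OCCO3 | intermediate
22 | (3R)-alcohol of 21 (equatorial 3-OH) | C[Si](C)(C)C#CCC[C@@H]1[C@]2(C)CC[C@@H](O)C(C)(C)[C@H]2CCC13OCCO3 | intermediate
23 | 9-epi hydroxy ketone (ketal removed, silyl group still on) | C[Si](C)(C)C#CCC[C@@H]1[C@]2(C)CC[C@@H](O)C(C)(C)[C@H]2CCC1=O | intermediate (not isolated)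
24 | (3R,5S,9S,10R)-9-(but-3-yn-1-yl)-3-hydroxy-4,4,10-trimethyl-trans-decalin-8-one | C#CCC[C@H]1[C@]2(C)CC[C@@H](O)C(C)(C)[C@H]2CCC1=O | intermediate
25 | 8-ethenyl-3,8-diol (8-OH axial, syn to C10 methyl) | C#CCC[C@H]1[C@]2(C)CC[C@@H](O)C(C)(C)[C@H]2CC[C@]1(O)C=C | intermediate
26 | ynoic acid of 25 | OC(=O)C#CCC[C@H]1[C@]2(C)CC[C@@H](O)C(C)(C)[C@H]2CC[C@]1(O)C=C | intermediate (not isolated)
27 | methyl ynoate | COC(=O)C#CCC[C@H]1[C@]2(C)CC[C@@H](O)C(C)(C)[C@H]2CC[C@]1(O)C=C | intermediate
28 | methyl (Z)-enoate bearing the 8-ethenyl-8-ol | COC(=O)/C=C(/C)CC[C@H]1[C@]2(C)CC[C@@H](O)C(C)(C)[C@H]2CC[C@]1(O)C=C | intermediate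
29 | ozonide of 28 (1,2,4-trioxolan-3-yl on C8) | COC(=O)/C=C(/C)CC[C@H]1[C@]2(C)CC[C@@H](O)C(C)(C)[C@H]2CC[C@]1(O)C3OCOO3 | intermediate (not isolated)
30 | methyl (2Z)-5-[(1S,2R,4aS,6R,8aR)-2-formyl-2,6-dihydroxy-5,5,8a-trimethyldecahydronaphthalen-1-yl]-3-methylpent-2-enoate | COC(=O)/C=C(/C)CC[C@H]1[C@]2(C)CC[C@@H](O)C(C)(C)[C@H]2CC[C@]1(O)C=O | target

**Step count**
Total: 17 steps. Longest linear sequence: 16 steps (steps 1–5 and 7–17 from compound 1); step 6 prepares triflate 12.

**Steps most likely to fail**

Step 7. C-alkylation of the hindered enolate next to quaternary C10 may lose out to O-alkylation, to proton transfer followed by alkylation at C7, or to attack of MeLi on the ester while the enolate is generated. The fallback sets out from 10 and comes back at 15. Silyl enol ether 10 is used directly as the nucleophile in a Mukaiyama–Michael addition to acrolein (BF3·OEt2, CH2Cl2, −78 °C) to give keto aldehyde F1. Aldehyde-selective Seyferth–Gilbert homologation with the Ohira–Bestmann reagent (K2CO3, MeOH) gives terminal alkyne F2. Ketalization as in step 8 gives ketal F3, and deprotonation of the alkyne (n-BuLi, THF, −78 °C) followed by TMSCl returns 15.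

Step 11. The organolithium formed by exchange may be protonated or may fail to add to the shielded ester, or early collapse of the tetrahedral adduct may allow a second addition. The fallback sets out from 18 and comes back at 21. Iodo ester 18 is reduced with DIBAL-H (CH2Cl2, −78 to 0 °C, primary iodide left intact) to iodo alcohol F4 and oxidized with Dess–Martin periodinane to iodo aldehyde F5. A Barbier-type closure with SmI2 (THF/HMPA) forms the same C2–C3 bond at the alcohol level and gives 22 together with its C3 epimer F6. Oxidation of the mixture with Dess–Martin periodinane returns ketone 21.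

Step 17. Chemoselectivity between the vinyl group and the enoate may be lost, and the α-hydroxy aldehyde may be degraded oxidatively. The fallback sets out from 24 and comes back at 30; it brings in C17 at the alcohol level. Ketone 24 is treated with (isopropoxydimethylsilyl)methylmagnesium chloride (same equatorial approach) to give β-hydroxysilane F7, and Tamao oxidation (H2O2, KF, KHCO3) gives triol F8. Carboxylation and esterification as in step 15 (one more equivalent of n-BuLi) give ynoic acid F9 and then ynoate F10. Cuprate addition as in step 16 gives enoate triol F11. Oxoammonium oxidation of the primary alcohol (TEMPO, N-chlorosuccinimide, Bu4NCl, buffered CH2Cl2/water) gives 30.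

**Further compounds**
F1 | step 7 | methyl 2-[(1S,2R,3R)-2-ethenyl-2-methyl-4-oxo-3-(3-oxopropyl)cyclohexyl]-2-methylpropanoate | O=CCC[C@@H]1[C@](C)(C=C)[C@@H](C(C)(C)C(=O)OC)CCC1=O
F2 | step 7 | methyl 2-[(1S,2R,3R)-3-(but-3-yn-1-yl)-2-ethenyl-2-methyl-4-oxocyclohexyl]-2-methylpropanoate | C#CCC[C@@H]1[C@](C)(C=C)[C@@H](C(C)(C)C(=O)OC)CCC1=O
F3 | step 7 | ethylene ketal of F2 | C#CCC[C@@H]1[C@](C)(C=C)[C@@H](C(C)(C)C(=O)OC)CCC12OCCO2
F4 | step 11 | iodo alcohol (CH2OH in place of the ester of 18) | C[Si](C)(C)C#CCC[C@@H]1[C@](C)(CCI)[C@@H](C(C)(C)CO)CCC12OCCO2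
F5 | step 11 | iodo aldehyde (CHO in place of the ester of 18) | C[Si](C)(C)C#CCC[C@@H]1[C@](C)(CCI)[C@@H](C(C)(C)C=O)CCC12OCCO2
F6 | step 11 | C3 epimer of 22 (axial 3-OH) | C[Si](C)(C)C#CCC[C@@H]1[C@]2(C)CC[C@H](O)C(C)(C)[C@H]2CCC13OCCO3
F7 | step 17 | β-hydroxysilane (C8 bears OH and CH2SiMe2(OiPr)) | C#CCC[C@H]1[C@]2(C)CC[C@@H](O)C(C)(C)[C@H]2CC[C@]1(O)C[Si](C)(C)OC(C)C
F8 | step 17 | 3,8,17-triol with but-3-ynyl chain | C#CCC[C@H]1[C@]2(C)CC[C@@H](O)C(C)(C)[C@H]2CC[C@]1(O)CO
F9 | step 17 | ynoic acid of F8 | OC(=O)C#CCC[C@H]1[C@]2(C)CC[C@@H](O)C(C)(C)[C@H]2CC[C@]1(O)CO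
F10 | step 17 | methyl ynoate of F8 | COC(=O)C#CCC[C@H]1[C@]2(C)CC[C@@H](O)C(C)(C)[C@H]2CC[C@]1(O)CO
F11 | step 17 | methyl (Z)-enoate 3,8,17-triol | COC(=O)/C=C(/C)CC[C@H]1[C@]2(C)CC[C@@H](O)C(C)(C)[C@H]2CC[C@]1(O)CO
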